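The C2–C3 bond of the dihydrofuran ring is the one disconnection on which the route rests. C2 (bound to O1) and C3 (bearing the ester oxygen) are both oxygenated, and C2 carries an isopropenyl group. That is the pattern left when a 2-methyl-γ-aryloxyallylboron adds through its γ-carbon to a formyl group ortho to the aryl ether oxygen. In one operation an iridium hydride transposes the double bond of an alkenylboronate and a chiral phosphoric acid directs the allylboration, forming C2–C3, closing the furan ring and setting both stereocentres trans. The precursor is a 5-acetylbenzaldehyde with a 3,4-dimethoxybenzyl-protected phenol para to the formyl group and an O–CH2–C(CH3)=CH–Bpin ether ortho to it.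

Key step: step 5

Assumption: (R)-TRIP, (R)-3,3'-bis(2,4,6-triisopropylphenyl)-1,1'-binaphthyl-2,2'-diyl hydrogen phosphate, is taken to favour Re-face attack on the formyl group as it does with untethered aryl aldehydes; should the tether reverse this, the mirror-image acid is used.

Design remarks (Bpin = 4,4,5,5-tetramethyl-1,3,2-dioxaborolan-2-yl; DMB = 3,4-dimethoxybenzyl):
- The phenol is carried as a DMB ether and freed last under neutral oxidative conditions. After ring closure the C3–O bond is benzylic and activated by O1 and the C6 oxygen, so acid must be avoided from step 5 onward.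
- The C3 hydroxyl is esterified before the phenol is freed, so no alcohol/phenol selectivity is needed.
- The bromide is converted directly to the aldehyde by palladium catalysis, so the ketone needs no ketal.
- The alkenylboronate may be carried as an E/Z mixture, since step 5 erases that geometry.

Step 1
Reactants: 1 1-(5-bromo-4-fluoro-2-hydroxyphenyl)ethanone
Product: 2 1-[5-bromo-2-(3,4-dimethoxybenzyloxy)-4-fluorophenyl]ethanone
Conditions: 3,4-dimethoxybenzyl chloride, K2CO3, KI (cat.), DMF, 50 °C
Reagents that add atoms: 3,4-dimethoxybenzyl chloride, COc1ccc(CCl)cc1OC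
Why: Williamson O-benzylation of the acetyl-chelated phenoxide; the fluoride, activated only by the para acetyl group, should not undergo SNAr with this weak nucleophile at 50 °C.

Step 2
Reactants: 2 1-[5-bromo-2-(3,4-dimethoxybenzyloxy)-4-fluorophenyl]ethanone
Product: 3 5-acetyl-4-(3,4-dimethoxybenzyloxy)-2-fluorobenzaldehyde
Conditions: Pd(OAc)2 (3 mol%), dppb, N-formylsaccharin, Et3SiH, Na2CO3, DMF, 80 °C
Reagents that add atoms: N-formylsaccharin, O=CN1C(=O)c2ccccc2S1(=O)=O
Why: Palladium-catalysed reductive carbonylation of the aryl bromide (oxidative addition to zerovalent palladium, insertion of CO released from N-formylsaccharin, Si–H reduction of the acylpalladium) should give the aldehyde directly, leaving C–F, the ketone and the benzyl ether untouched.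

Step 3
Reactants: 3 5-acetyl-4-(3,4-dimethoxybenzyloxy)-2-fluorobenzaldehyde; 4 2-methylprop-2-en-1-ol
Product: 5 5-acetyl-4-(3,4-dimethoxybenzyloxy)-2-[(2-methylprop-2-en-1-yl)oxy]benzaldehyde
Conditions: 4 (3 equiv), Cs2CO3, DMF, rt
Reagents that add atoms: none
Why: SNAr: the fluoride is ortho to formyl and para to acetyl, so the doubly stabilised Meisenheimer adduct should form at room temperature with carbonate-generated alkoxide, while the benzyloxy group on the other activated carbon is a far poorer leaving group and the mild base keeps aldol condensation slow.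

Step 4
Reactants: 5 5-acetyl-4-(3,4-dimethoxybenzyloxy)-2-[(2-methylprop-2-en-1-yl)oxy]benzaldehyde; 6 vinylboronic acid pinacol ester
Product: 7 5-acetyl-4-(3,4-dimethoxybenzyloxy)-2-{[(E)-2-methyl-3-(4,4,5,5-tetramethyl-1,3,2-dioxaborolan-2-yl)prop-2-en-1-yl]oxy}benzaldehyde
Conditions: 6 (4 equiv), second-generation Hoveyda–Grubbs catalyst RuCl2(H2IMes)(=CH-C6H4-2-OiPr) (10 mol%, in portions), CH2Cl2, 40 °C
Reagents that add atoms: none
Why: Olefin cross-metathesis of a 1,1-disubstituted alkene with a vinylboronate, a known entry to trisubstituted alkenylboronates: the methallyl ether cannot homodimerise, loss of ethylene drives the exchange, and boron should sit mainly trans to the larger CH2OAr group.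

Step 5
Reactants: 7 5-acetyl-4-(3,4-dimethoxybenzyloxy)-2-{[(E)-2-methyl-3-(4,4,5,5-tetramethyl-1,3,2-dioxaborolan-2-yl)prop-2-en-1-yl]oxy}benzaldehyde
Product: 10 1-[(2R,3S)-6-(3,4-dimethoxybenzyloxy)-3-hydroxy-2-(prop-1-en-2-yl)-2,3-dihydro-1-benzofuran-5-yl]ethanone, via allylboronate 8 (not isolated), via borate ester 9 (not isolated)
Conditions: [Ir(cod)(PPh2Me)2]PF6 (5 mol%, activated with H2, then argon purge), (R)-TRIP (10 mol%), 4 Å MS, CH2Cl2, 0 °C to rt; aq. NaHCO3
Reagents that add atoms: none
Why: Proposed new method: the iridium hydride formed from the cationic monovalent iridium precatalyst and H2 is expected to abstract an O–CH2 hydrogen (allylic and α to oxygen) and return it to the boron-bearing carbon through a π-allyl hydride, giving the conjugated (E)-enol ether 8, a γ-aryloxyallylboronate whose oxygen-bearing carbon is nucleophilic; the phosphoric acid, hydrogen-bonded to a dioxaborolane oxygen and to the formyl hydrogen, then delivers this γ-carbon to the ortho formyl carbon through a six-membered chair array of B, O, C, C, C and C, the B–CH2 carbon becoming the =CH2 of the isopropenyl group and borate 9 giving 10 on aqueous work-up. The closest known reactions are the iridium-transposition/chiral-phosphoric-acid allylboration of alkenylboronates with external aldehydes and the cyclisation of (E)-γ-(ω-formylalkoxy)allylboronates to trans-2-vinyl-3-hydroxy tetrahydropyrans and oxepanes; the aryl enol ether, the 2-methyl group and the benzo-fused five-membered ring are the untested extension. The furan ring closes by 5-exo-trig attack on the formyl carbon (C=O exocyclic), with the chair fused to the forming ring. The C2/C3 relative configuration follows from the E enol ether, which keeps O1 pseudo-equatorial next to the equatorial aryl carbon (anti adduct, hence trans ring), and the absolute configuration from (R)-TRIP exposing the Re face of the aldehyde, which gives 3S and therefore 2R. The step needs aldehyde over acetyl ketone (secured by the higher electrophilicity of CHO and the five-membered tether), O–CH2 over CH3 hydrogen abstraction (secured by the α-oxygen and the conjugation gained in 8; the methyl-derived isomer could only close a seven-membered ring) and catalysed over uncatalysed closure (both share the tether, so the acid should keep its rate advantage, helped by low temperature). Because C2–H of 10 is itself allylic and α to oxygen and C3–O is an activated benzylic bond, iridium loading and time are kept low and the mixture is quenched with base while the alcohol is still masked as borate 9.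

Step 6
Reactants: 11 3-methylfuran-2(5H)-one
Product: 14 4-methoxybenzyl (2Z)-4-acetoxy-2-methylbut-2-enoate, via potassium (2Z)-4-hydroxy-2-methylbut-2-enoate 12 (not isolated), via 4-methoxybenzyl (2Z)-4-hydroxy-2-methylbut-2-enoate 13 (not isolated)
Conditions: KOH (1.0 equiv), MeOH–H2O, rt, evaporate to dryness; 4-methoxybenzyl chloride, DMF, rt; then Ac2O, pyridine, DMAP (cat.), 0 °C
Reagents that add atoms: potassium hydroxide, [K+].[OH-] (oxygen kept in 14, potassium only in 12); 4-methoxybenzyl chloride, COc1ccc(CCl)cc1; acetic anhydride, CC(=O)OC(C)=O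
Why: Saponification opens the lactone with the Z geometry fixed by the ring, SN2 O-alkylation of the carboxylate caps the acid as an unactivated ester, and DMAP-catalysed acetylation then traps the γ-hydroxyl; this order is chosen because activating the free carboxyl next to the cis hydroxyl would re-close the butenolide.

Step 7
Reactants: 14 4-methoxybenzyl (2Z)-4-acetoxy-2-methylbut-2-enoate
Product: 15 (2Z)-4-acetoxy-2-methylbut-2-enoic acid
Conditions: TFA–CH2Cl2 (1:4), anisole (3 equiv), 0 °C
Reagents that add atoms: none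
Why: Acidolysis of the 4-methoxybenzyl ester (SN1 loss of the benzylic cation, trapped by anisole in a Friedel–Crafts alkylation) should free the acid, while the primary allylic acetate and the Z-enoate neither ionise nor isomerise in cold TFA.

Step 8
Reactants: 10 1-[(2R,3S)-6-(3,4-dimethoxybenzyloxy)-3-hydroxy-2-(prop-1-en-2-yl)-2,3-dihydro-1-benzofuran-5-yl]ethanone; 15 (2Z)-4-acetoxy-2-methylbut-2-enoic acid
Product: 17 (2R,3S)-5-acetyl-6-(3,4-dimethoxybenzyloxy)-2-(prop-1-en-2-yl)-2,3-dihydro-1-benzofuran-3-yl (2Z)-4-acetoxy-2-methylbut-2-enoate, via mixed anhydride 16 (not isolated)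
Conditions: 15, 2,4,6-Cl3C6H2COCl, Et3N, toluene, rt; then 10, toluene, 70 °C (no DMAP)
Reagents that add atoms: 2,4,6-trichlorobenzoyl chloride, O=C(Cl)c1c(Cl)cc(Cl)cc1Cl (its atoms stay in intermediate 16 only)
Why: Yamaguchi esterification without DMAP, the variant used for angelate-type Z-2-methylbut-2-enoates: the alcohol attacks the less hindered enoyl carbonyl of the mixed anhydride, C3–O is not broken so the configuration is retained, and omitting the nucleophilic catalyst avoids conjugate addition that would isomerise the Z alkene or expel the allylic acetate.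

Step 9
Reactants: 17 (2R,3S)-5-acetyl-6-(3,4-dimethoxybenzyloxy)-2-(prop-1-en-2-yl)-2,3-dihydro-1-benzofuran-3-yl (2Z)-4-acetoxy-2-methylbut-2-enoate
Product: 18 (2R,3S)-5-acetyl-6-hydroxy-2-(prop-1-en-2-yl)-2,3-dihydro-1-benzofuran-3-yl (2Z)-4-acetoxy-2-methylbut-2-enoate
Conditions: DDQ (1.5 equiv), CH2Cl2–pH 7 phosphate buffer (10:1), 0 °C to rt
Reagents that add atoms: none
Why: Oxidative debenzylation with DDQ (hydride abstraction from the electron-rich benzylic CH2, hydrolysis of the oxocarbenium ion) under buffered neutral conditions should release the acetyl-chelated phenol without the acid that would ionise the activated benzylic C3–O bond; the esters, the allylic acetate and both alkenes are inert to it.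

Compound list
1 | 1-(5-bromo-4-fluoro-2-hydroxyphenyl)ethanone | CC(=O)c1cc(Br)c(F)cc1O | starting material
2 | 1-[5-bromo-2-(3,4-dimethoxybenzyloxy)-4-fluorophenyl]ethanone | CC(=O)c1cc(Br)c(F)cc1OCc1ccc(OC)c(OC)c1 | intermediate
3 | 5-acetyl-4-(3,4-dimethoxybenzyloxy)-2-fluorobenzaldehyde | CC(=O)c1cc(C=O)c(F)cc1OCc1ccc(OC)c(OC)c1 | intermediate
4 | 2-methylprop-2-en-1-ol | C=C(C)CO | starting material
5 | 5-acetyl-4-(3,4-dimethoxybenzyloxy)-2-[(2-methylprop-2-en-1-yl)oxy]benzaldehyde | CC(=O)c1cc(C=O)c(OCC(C)=C)cc1OCc1ccc(OC)c(OC)c1 | intermediate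
6 | vinylboronic acid pinacol ester | C=CB1OC(C)(C)C(C)(C)O1 | starting material
7 | 5-acetyl-4-(3,4-dimethoxybenzyloxy)-2-{[(E)-2-methyl-3-(4,4,5,5-tetramethyl-1,3,2-dioxaborolan-2-yl)prop-2-en-1-yl]oxy}benzaldehyde | CC(=O)c1cc(C=O)c(OC/C(C)=C/B2OC(C)(C)C(C)(C)O2)cc1OCc1ccc(OC)c(OC)c1 | intermediate (key-step precursor)
8 | 5-acetyl-4-(3,4-dimethoxybenzyloxy)-2-{[(E)-2-methyl-3-(4,4,5,5-tetramethyl-1,3,2-dioxaborolan-2-yl)prop-1-en-1-yl]oxy}benzaldehyde | CC(=O)c1cc(C=O)c(O/C=C(\C)CB2OC(C)(C)C(C)(C)O2)cc1OCc1ccc(OC)c(OC)c1 | intermediate (not isolated)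
9 | 1-[(2R,3S)-6-(3,4-dimethoxybenzyloxy)-2-(prop-1-en-2-yl)-3-[(4,4,5,5-tetramethyl-1,3,2-dioxaborolan-2-yl)oxy]-2,3-dihydro-1-benzofuran-5-yl]ethanone | C=C(C)[C@H]1Oc2cc(OCc3ccc(OC)c(OC)c3)c(C(C)=O)cc2[C@@H]1OB1OC(C)(C)C(C)(C)O1 | intermediate (not isolated)
10 | 1-[(2R,3S)-6-(3,4-dimethoxybenzyloxy)-3-hydroxy-2-(prop-1-en-2-yl)-2,3-dihydro-1-benzofuran-5-yl]ethanone (trans) | C=C(C)[C@H]1Oc2cc(OCc3ccc(OC)c(OC)c3)c(C(C)=O)cc2[C@@H]1O | intermediate (key-step product)
11 | 3-methylfuran-2(5H)-one | CC1=CCOC1=O | starting material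
12 | potassium (2Z)-4-hydroxy-2-methylbut-2-enoate | O=C([O-])/C(C)=C\CO.[K+] | intermediate (not isolated)
13 | 4-methoxybenzyl (2Z)-4-hydroxy-2-methylbut-2-enoate | COc1ccc(COC(=O)/C(C)=C\CO)cc1 | intermediate (not isolated)
14 | 4-methoxybenzyl (2Z)-4-acetoxy-2-methylbut-2-enoate | COc1ccc(COC(=O)/C(C)=C\COC(C)=O)cc1 | intermediate
15 | (2Z)-4-acetoxy-2-methylbut-2-enoic acid | OC(=O)/C(C)=C\COC(C)=O | intermediate
16 | (2Z)-4-acetoxy-2-methylbut-2-enoic 2,4,6-trichlorobenzoic anhydride | O=C(OC(=O)/C(C)=C\COC(C)=O)c1c(Cl)cc(Cl)cc1Cl | intermediate (not isolated)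
17 | (2R,3S)-5-acetyl-6-(3,4-dimethoxybenzyloxy)-2-(prop-1-en-2-yl)-2,3-dihydro-1-benzofuran-3-yl (2Z)-4-acetoxy-2-methylbut-2-enoate | C=C(C)[C@H]1Oc2cc(OCc3ccc(OC)c(OC)c3)c(C(C)=O)cc2[C@@H]1OC(=O)/C(C)=C\COC(C)=O | intermediate
18 | (2R,3S)-5-acetyl-6-hydroxy-2-(prop-1-en-2-yl)-2,3-dihydro-1-benzofuran-3-yl (2Z)-4-acetoxy-2-methylbut-2-enoate | C=C(C)[C@H]1Oc2cc(O)c(C(C)=O)cc2[C@@H]1OC(=O)/C(C)=C\COC(C)=O | target

Total step count: 9. Longest linear sequence: 7 (steps 1, 2, 3, 4, 5, 8, 9); steps 6 and 7 form the acid branch.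

Steps most likely to fail

Step 5 (proposed new method). Three things may go wrong. Hydrogen migration may go toward the methyl group, or the enol-ether geometry may be lost, leading to seven-membered or cis-fused closure. Uncatalysed ring closure may outrun the chiral acid and erode enantiomeric purity. Continued double-bond migration or dehydration may lead toward the benzofuran. The fallback uses known chemistry, sets out from 2 and comes back at 10, and forms the O1–C2 bond instead of C2–C3. Suzuki–Miyaura coupling of 2 with (E)-4,4,5,5-tetramethyl-2-(3-methylbuta-1,3-dien-1-yl)-1,3,2-dioxaborolane (Pd(dppf)Cl2, K3PO4, dioxane–H2O, 80 °C) should give 1-{2-(3,4-dimethoxybenzyloxy)-4-fluoro-5-[(E)-3-methylbuta-1,3-dien-1-yl]phenyl}ethanone F1. SNAr hydroxylation of the fluoride para to acetyl (KOH, DMSO–H2O, 80 °C) should give 1-{2-(3,4-dimethoxybenzyloxy)-4-hydroxy-5-[(E)-3-methylbuta-1,3-dien-1-yl]phenyl}ethanone F2. Shi epoxidation of the trans-disubstituted styrenyl alkene with the L-sorbose-derived enantiomer of the fructose ketone (Oxone, K2CO3 buffer, MeCN–dimethoxymethane, 0 °C) should give 1-{2-(3,4-dimethoxybenzyloxy)-4-hydroxy-5-[(2S,3S)-3-(prop-1-en-2-yl)oxiran-2-yl]phenyl}ethanone F3. In the basic medium its phenoxide should open the epoxide at the allylic carbon with inversion, giving the trans (2R,3S) alcohol 10.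

Step 4. The hindered 1,1-disubstituted allylic ether may turn over slowly, the catalyst may decay, and the vinylboronate may self-metathesise. The fallback sets out from 3 and comes back at 7, forming the C–B bond by Miyaura borylation instead. SNAr of 3 with (E)-3-iodo-2-methylprop-2-en-1-ol (from propargyl alcohol by zirconium-catalysed methylalumination and iodinolysis; Cs2CO3, DMF, rt) should give 5-acetyl-4-(3,4-dimethoxybenzyloxy)-2-{[(E)-3-iodo-2-methylprop-2-en-1-yl]oxy}benzaldehyde F4. Borylation with bis(pinacolato)diboron (PdCl2(PPh3)2, PPh3, KOPh, toluene, 50 °C) proceeds with retention of alkene geometry and should return 7.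

Step 8. Acylation of the hindered benzylic alcohol by the α-branched Z-enoyl donor may be slow, the enoate may isomerise from Z to E, or heating may cause elimination toward the benzofuran. The fallback sets out from 10 and comes back at 17, building the Z alkene on the substrate. Carbodiimide coupling of 10 with 2-[bis(2,2,2-trifluoroethoxy)phosphoryl]propanoic acid (EDC·HCl, DMAP cat., CH2Cl2, 0 °C) should give (2R,3S)-5-acetyl-6-(3,4-dimethoxybenzyloxy)-2-(prop-1-en-2-yl)-2,3-dihydro-1-benzofuran-3-yl 2-[bis(2,2,2-trifluoroethoxy)phosphoryl]propanoate F5. Still–Gennari olefination with 2-oxoethyl acetate (KHMDS, 18-crown-6, THF, −78 °C; one equivalent of base, so the aryl methyl ketone is not enolised) should give 17 with the Z geometry under kinetic control.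

Further compounds
F1 | step 5 | 1-{2-(3,4-dimethoxybenzyloxy)-4-fluoro-5-[(E)-3-methylbuta-1,3-dien-1-yl]phenyl}ethanone | C=C(C)/C=C/c1cc(C(C)=O)c(OCc2ccc(OC)c(OC)c2)cc1F
F2 | step 5 | 1-{2-(3,4-dimethoxybenzyloxy)-4-hydroxy-5-[(E)-3-methylbuta-1,3-dien-1-yl]phenyl}ethanone | C=C(C)/C=C/c1cc(C(C)=O)c(OCc2ccc(OC)c(OC)c2)cc1O
F3 | step 5 | 1-{2-(3,4-dimethoxybenzyloxy)-4-hydroxy-5-[(2S,3S)-3-(prop-1-en-2-yl)oxiran-2-yl]phenyl}ethanone | C=C(C)[C@@H]1O[C@H]1c1cc(C(C)=O)c(OCc2ccc(OC)c(OC)c2)cc1O
F4 | step 4 | 5-acetyl-4-(3,4-dimethoxybenzyloxy)-2-{[(E)-3-iodo-2-methylprop-2-en-1-yl]oxy}benzaldehyde | CC(=O)c1cc(C=O)c(OC/C(C)=C/I)cc1OCc1ccc(OC)c(OC)c1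
F5 | step 8 | (2R,3S)-5-acetyl-6-(3,4-dimethoxybenzyloxy)-2-(prop-1-en-2-yl)-2,3-dihydro-1-benzofuran-3-yl 2-[bis(2,2,2-trifluoroethoxy)phosphoryl]propanoate | C=C(C)[C@H]1Oc2cc(OCc3ccc(OC)c(OC)c3)c(C(C)=O)cc2[C@@H]1OC(=O)C(C)P(=O)(OCC(F)(F)F)OCC(F)(F)F
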